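**Retrosynthetic overview**
1. Target 34 ⇐ methyl ester 32 ⇐ enol triflate 31 ⇐ trans-fused bicyclic ketone 29 (C3 ethyl by cross-coupling, acid by SN2 demethylation).
2. 29 ⇐ acyclic tetraenone ester 28 by an intramolecular Diels–Alder reaction: ring A (cyclohexene) and ring B (five-membered ring) close in the same step; the ring B alkene is made last.
3. 28 ⇐ homoallylic alcohol 26 ⇐ trienal 23 + methyl 2-(bromomethyl)acrylate 24: an intermolecular zinc-mediated carbonyl allylation forms C3–C4 and joins the diene fragment to the dienophile fragment (key step).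
4. 23 ⇐ aldehyde 13 by two Wittig homologations and one Horner–Wadsworth–Emmons olefination.
5. 13 ⇐ Evans allylation of propionyl oxazolidinone 1, which makes the only stereocentre carried into the cycloaddition.

Assumption: the target is taken exactly as the SMILES reads, i.e. the (1R,3aR,4R,5S,7aS) trans-fused isomer in indene numbering (C4 bears CO2H; ring A = C3a–C7a, ring B = C1–C3/C3a/C7a).

**Route**

Step 1
Reactants: 1 (4S)-4-benzyl-3-propanoyl-1,3-oxazolidin-2-one; 2 3-iodoprop-1-ene (allyl iodide)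
Product: 4 (4S)-4-benzyl-3-[(2R)-2-methylpent-4-enoyl]-1,3-oxazolidin-2-one, via sodium Z-enolate 3 (not isolated)
Conditions: NaN(SiMe3)2, THF, −78 °C; then 2, −78 to −45 °C
Reagents that add atoms: none
Why: Evans asymmetric alkylation, in which the chelated Z-enolate is allylated on the face opposite the benzyl group and so sets the 2R methyl stereocentre (the future C1 of the target).

Step 2
Reactants: 4 (4S)-4-benzyl-3-[(2R)-2-methylpent-4-enoyl]-1,3-oxazolidin-2-one
Product: 6 (3R)-4-[(4S)-4-benzyl-2-oxo-1,3-oxazolidin-3-yl]-3-methyl-4-oxobutanal, via ozonide 5 (not isolated)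
Conditions: O3, CH2Cl2, −78 °C; then Me2S, −78 °C to rt
Reagents that add atoms: ozone [O-][O+]=O
Why: Ozonolysis with reductive work-up cleaves the only alkene and leaves the imide and the stereocentre untouched.

Step 3
Reactants: 6 (3R)-4-[(4S)-4-benzyl-2-oxo-1,3-oxazolidin-3-yl]-3-methyl-4-oxobutanal
Product: 7 (4S)-4-benzyl-3-[(2R)-3-(1,3-dioxolan-2-yl)-2-methylpropanoyl]-1,3-oxazolidin-2-one
Conditions: Me3SiOCH2CH2OSiMe3, TMSOTf (cat.), CH2Cl2, −78 °C; pyridine quench
Reagents that add atoms: 1,2-bis(trimethylsilyloxy)ethane C[Si](C)(C)OCCO[Si](C)(C)C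
Why: Noyori acetalisation under aprotic conditions masks the aldehyde as a dioxolane that survives hydride, ylide and base in the following steps.

Step 4
Reactants: 7 (4S)-4-benzyl-3-[(2R)-3-(1,3-dioxolan-2-yl)-2-methylpropanoyl]-1,3-oxazolidin-2-one
Product: 8 (2R)-3-(1,3-dioxolan-2-yl)-2-methylpropan-1-ol
Conditions: LiBH4, H2O (1 equiv), Et2O, 0 °C; aq. NaOH work-up
Reagents that add atoms: none
Why: Reductive removal of the Evans auxiliary, in which LiBH4 attacks only the exocyclic imide carbonyl and does not touch the alpha stereocentre.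

Step 5
Reactants: 9 ethyl 2-bromobutanoate; 10 triphenylphosphane
Product: 12 ethyl 2-(triphenyl-λ5-phosphanylidene)butanoate, via phosphonium bromide 11 (not isolated)
Conditions: toluene, 90 °C; then aq. NaOH, CH2Cl2, 0 °C
Reagents that add atoms: none
Why: SN2 quaternisation of the phosphane by the alpha-bromo ester followed by deprotonation gives the stabilised Wittig ylide.

Step 6
Reactants: 8 (2R)-3-(1,3-dioxolan-2-yl)-2-methylpropan-1-ol; 12 ethyl 2-(triphenyl-λ5-phosphanylidene)butanoate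
Product: 14 ethyl (2E,4R)-5-(1,3-dioxolan-2-yl)-2-ethyl-4-methylpent-2-enoate, via aldehyde 13 (not isolated)
Conditions: Dess–Martin periodinane, pyridine, CH2Cl2, 0 °C to rt; then 12, rt to 40 °C
Reagents that add atoms: none
Why: Buffered Dess–Martin oxidation gives the epimerisable aldehyde, which is trapped at once in an E-selective Wittig reaction of the stabilised ylide.

Step 7
Reactants: 14 ethyl (2E,4R)-5-(1,3-dioxolan-2-yl)-2-ethyl-4-methylpent-2-enoate
Product: 15 (2E,4R)-5-(1,3-dioxolan-2-yl)-2-ethyl-4-methylpent-2-en-1-ol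
Conditions: iBu2AlH, CH2Cl2, −78 °C; aq. KNaC4H4O6
Reagents that add atoms: none
Why: 1,2-Reduction of the enoate by the aluminium hydride at low temperature gives the allylic alcohol without touching the acetal or the alkene.

Step 8
Reactants: 15 (2E,4R)-5-(1,3-dioxolan-2-yl)-2-ethyl-4-methylpent-2-en-1-ol
Product: 16 (2E,4R)-5-(1,3-dioxolan-2-yl)-2-ethyl-4-methylpent-2-enal
Conditions: MnO2, CH2Cl2, rt
Reagents that add atoms: none
Why: Allylic oxidation with MnO2 is selective for the allylic alcohol and does not isomerise the alkene.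

Step 9
Reactants: 16 (2E,4R)-5-(1,3-dioxolan-2-yl)-2-ethyl-4-methylpent-2-enal; 12 ethyl 2-(triphenyl-λ5-phosphanylidene)butanoate
Product: 17 ethyl (2E,4E,6R)-7-(1,3-dioxolan-2-yl)-2,4-diethyl-6-methylhepta-2,4-dienoate
Conditions: toluene, 90 °C
Reagents that add atoms: none
Why: A second E-selective Wittig olefination with the stabilised ylide builds the second trisubstituted alkene.

Step 10
Reactants: 17 ethyl (2E,4E,6R)-7-(1,3-dioxolan-2-yl)-2,4-diethyl-6-methylhepta-2,4-dienoate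
Product: 18 (2E,4E,6R)-7-(1,3-dioxolan-2-yl)-2,4-diethyl-6-methylhepta-2,4-dien-1-ol
Conditions: iBu2AlH, CH2Cl2, −78 °C; aq. KNaC4H4O6
Reagents that add atoms: none
Why: 1,2-Reduction of the dienoate to the dienol, as in step 7.

Step 11
Reactants: 18 (2E,4E,6R)-7-(1,3-dioxolan-2-yl)-2,4-diethyl-6-methylhepta-2,4-dien-1-ol
Product: 19 (2E,4E,6R)-7-(1,3-dioxolan-2-yl)-2,4-diethyl-6-methylhepta-2,4-dienal
Conditions: MnO2, CH2Cl2, rt
Reagents that add atoms: none
Why: Allylic oxidation with MnO2, as in step 8.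

Step 12
Reactants: 19 (2E,4E,6R)-7-(1,3-dioxolan-2-yl)-2,4-diethyl-6-methylhepta-2,4-dienal; 20 diethyl benzylphosphonate
Product: 22 2-[(2R,3E,5E,7E)-4,6-diethyl-2-methyl-8-phenylocta-3,5,7-trien-1-yl]-1,3-dioxolane, via sodium phosphonate carbanion 21 (not isolated)
Conditions: NaH, THF, 0 °C; then 19, −78 °C to rt
Reagents that add atoms: none
Why: Horner–Wadsworth–Emmons olefination with the preformed benzyl phosphonate anion gives the E-styryl alkene, and addition at low temperature avoids vinylogous deprotonation at C6.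

Step 13
Reactants: 22 2-[(2R,3E,5E,7E)-4,6-diethyl-2-methyl-8-phenylocta-3,5,7-trien-1-yl]-1,3-dioxolane
Product: 23 (3R,4E,6E,8E)-5,7-diethyl-3-methyl-9-phenylnona-4,6,8-trienal
Conditions: 1 M aq. HCl, THF, rt
Reagents that add atoms: water O
Why: Acetal hydrolysis in dilute acid frees the aldehyde, and C3 is beta to the carbonyl so it cannot epimerise.

Step 14
Reactants: 23 (3R,4E,6E,8E)-5,7-diethyl-3-methyl-9-phenylnona-4,6,8-trienal; 24 methyl 2-(bromomethyl)prop-2-enoate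
Product: 26 methyl (6R,7E,9E,11E)-8,10-diethyl-4-hydroxy-6-methyl-2-methylidene-12-phenyldodeca-7,9,11-trienoate (both C4 epimers), via allylzinc bromide 25 (not isolated)
Conditions: Zn dust, THF/sat. aq. NH4Cl, 0 °C to rt
Reagents that add atoms: none
Why: Barbier-type carbonyl allylation, in which the allylzinc reagent adds to the aldehyde and joins the triene fragment to the acrylate fragment at C3–C4; the new carbinol centre is uncontrolled and is removed in the next step.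

Step 15
Reactants: 26 methyl (6R,7E,9E,11E)-8,10-diethyl-4-hydroxy-6-methyl-2-methylidene-12-phenyldodeca-7,9,11-trienoate
Product: 28 methyl (2E,6R,7E,9E,11E)-8,10-diethyl-2,6-dimethyl-4-oxo-12-phenyldodeca-2,7,9,11-tetraenoate, via methylidene ketone 27 (not isolated)
Conditions: Dess–Martin periodinane, pyridine, CH2Cl2, 0 °C; then Et3N (0.3 equiv), 0 °C to rt
Reagents that add atoms: none
Why: Dess–Martin oxidation gives the doubly activated methylene ketone, and base-mediated 1,3-prototropic isomerisation moves the alkene into conjugation with both carbonyls as the more stable E (trans-diacyl) isomer.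

Step 16
Reactants: 28 methyl (2E,6R,7E,9E,11E)-8,10-diethyl-2,6-dimethyl-4-oxo-12-phenyldodeca-2,7,9,11-tetraenoate
Product: 29 methyl (1R,3aS,4R,5S,7aS)-5,7-diethyl-1,4-dimethyl-3-oxo-5-[(E)-2-phenylethenyl]-2,3,3a,4,5,7a-hexahydro-1H-indene-4-carboxylate
Conditions: toluene (5 mM), BHT (cat.), 80 °C
Reagents that add atoms: none
Why: Intramolecular Diels–Alder reaction through the ester-endo, tether-anti transition state, with the C6 methyl group anti to the incoming dienophile (C6–H eclipses C7=C8 to avoid A(1,3) strain with the C8 ethyl group), which closes rings A and B together and sets C3a, C4, C5 and C7a relative to C1.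

Step 17
Reactants: 29 methyl (1R,3aS,4R,5S,7aS)-5,7-diethyl-1,4-dimethyl-3-oxo-5-[(E)-2-phenylethenyl]-2,3,3a,4,5,7a-hexahydro-1H-indene-4-carboxylate
Product: 31 methyl (1S,3aS,4R,5S,7aS)-5,7-diethyl-1,4-dimethyl-5-[(E)-2-phenylethenyl]-3-[(trifluoromethanesulfonyl)oxy]-3a,4,5,7a-tetrahydro-1H-indene-4-carboxylate, via potassium enolate 30 (not isolated)
Conditions: KN(SiMe3)2, THF, −78 °C; then PhNTf2, −78 to 0 °C
Reagents that add atoms: N-phenylbis(trifluoromethanesulfonimide) O=S(=O)(N(c1ccccc1)S(=O)(=O)C(F)(F)F)C(F)(F)F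
Why: Kinetic deprotonation at the less hindered C2 methylene and O-triflation place the enol triflate away from the ring fusion, so C3a is not epimerised (the C1 descriptor changes only because of CIP priorities).

Step 18
Reactants: 31 methyl (1S,3aS,4R,5S,7aS)-5,7-diethyl-1,4-dimethyl-5-[(E)-2-phenylethenyl]-3-[(trifluoromethanesulfonyl)oxy]-3a,4,5,7a-tetrahydro-1H-indene-4-carboxylate
Product: 32 methyl (1R,3aR,4R,5S,7aS)-3,5,7-triethyl-1,4-dimethyl-5-[(E)-2-phenylethenyl]-3a,4,5,7a-tetrahydro-1H-indene-4-carboxylate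
Conditions: Et2Zn, Pd(dppf)Cl2 (5 mol %), THF, 60 °C
Reagents that add atoms: diethylzinc CC[Zn]CC
Why: Negishi cross-coupling of the alkenyl triflate, where the wide-bite-angle ligand favours reductive elimination over beta-hydride elimination and the hindered ester is inert.

Step 19
Reactants: 32 methyl (1R,3aR,4R,5S,7aS)-3,5,7-triethyl-1,4-dimethyl-5-[(E)-2-phenylethenyl]-3a,4,5,7a-tetrahydro-1H-indene-4-carboxylate
Product: 34 spiculoic acid B, (1R,3aR,4R,5S,7aS)-3,5,7-triethyl-1,4-dimethyl-5-[(E)-2-phenylethenyl]-3a,4,5,7a-tetrahydro-1H-indene-4-carboxylic acid, via sodium carboxylate 33 (not isolated)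
Conditions: NaSEt, DMF, 90 °C; then 1 M aq. HCl, 0 °C
Reagents that add atoms: none
Why: SN2 demethylation by thiolate at the methyl carbon avoids both the very hindered carbonyl and acid-promoted lactonisation onto the alkenes, and protonation then gives the acid with no stereocentre touched.

**Compound list**
1 | (4S)-4-benzyl-3-propanoyl-1,3-oxazolidin-2-one | CCC(=O)N1[C@@H](Cc2ccccc2)COC1=O | starting material
2 | 3-iodoprop-1-ene (allyl iodide) | C=CCI | starting material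
3 | sodium (Z)-enolate of 1 | C/C=C(\[O-])N1[C@@H](Cc2ccccc2)COC1=O.[Na+] | intermediate
4 | (4S)-4-benzyl-3-[(2R)-2-methylpent-4-enoyl]-1,3-oxazolidin-2-one | C=CC[C@@H](C)C(=O)N1[C@@H](Cc2ccccc2)COC1=O | intermediate
5 | (4S)-4-benzyl-3-[(2R)-2-methyl-3-(1,2,4-trioxolan-3-yl)propanoyl]-1,3-oxazolidin-2-one | C1(OCOO1)C[C@@H](C)C(=O)N2[C@@H](Cc3ccccc3)COC2=O | intermediate
6 | (3R)-4-[(4S)-4-benzyl-2-oxo-1,3-oxazolidin-3-yl]-3-methyl-4-oxobutanal | O=CC[C@@H](C)C(=O)N1[C@@H](Cc2ccccc2)COC1=O | intermediate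
7 | (4S)-4-benzyl-3-[(2R)-3-(1,3-dioxolan-2-yl)-2-methylpropanoyl]-1,3-oxazolidin-2-one | C1(OCCO1)C[C@@H](C)C(=O)N2[C@@H](Cc3ccccc3)COC2=O | intermediate
8 | (2R)-3-(1,3-dioxolan-2-yl)-2-methylpropan-1-ol | C1(OCCO1)C[C@@H](C)CO | intermediate
9 | ethyl 2-bromobutanoate (racemic) | CCC(Br)C(=O)OCC | starting material
10 | triphenylphosphane | c1ccc(cc1)P(c1ccccc1)c1ccccc1 | starting material
11 | (1-ethoxy-1-oxobutan-2-yl)triphenylphosphonium bromide | CCC(C(=O)OCC)[P+](c1ccccc1)(c1ccccc1)c1ccccc1.[Br-] | intermediate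
12 | ethyl 2-(triphenyl-λ5-phosphanylidene)butanoate | CCC(C(=O)OCC)=P(c1ccccc1)(c1ccccc1)c1ccccc1 | intermediate
13 | (2R)-3-(1,3-dioxolan-2-yl)-2-methylpropanal | C1(OCCO1)C[C@@H](C)C=O | intermediate
14 | ethyl (2E,4R)-5-(1,3-dioxolan-2-yl)-2-ethyl-4-methylpent-2-enoate | C1(OCCO1)C[C@@H](C)/C=C(CC)/C(=O)OCC | intermediate
15 | (2E,4R)-5-(1,3-dioxolan-2-yl)-2-ethyl-4-methylpent-2-en-1-ol | C1(OCCO1)C[C@@H](C)/C=C(CC)/CO | intermediate
16 | (2E,4R)-5-(1,3-dioxolan-2-yl)-2-ethyl-4-methylpent-2-enal | C1(OCCO1)C[C@@H](C)/C=C(CC)/C=O | intermediate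
17 | ethyl (2E,4E,6R)-7-(1,3-dioxolan-2-yl)-2,4-diethyl-6-methylhepta-2,4-dienoate | C1(OCCO1)C[C@@H](C)/C=C(CC)/C=C(CC)/C(=O)OCC | intermediate
18 | (2E,4E,6R)-7-(1,3-dioxolan-2-yl)-2,4-diethyl-6-methylhepta-2,4-dien-1-ol | C1(OCCO1)C[C@@H](C)/C=C(CC)/C=C(CC)/CO | intermediate
19 | (2E,4E,6R)-7-(1,3-dioxolan-2-yl)-2,4-diethyl-6-methylhepta-2,4-dienal | C1(OCCO1)C[C@@H](C)/C=C(CC)/C=C(CC)/C=O | intermediate
20 | diethyl benzylphosphonate | CCOP(=O)(Cc1ccccc1)OCC | starting material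
21 | sodium salt of the diethyl benzylphosphonate carbanion | CCOP(=O)([CH-]c1ccccc1)OCC.[Na+] | intermediate
22 | 2-[(2R,3E,5E,7E)-4,6-diethyl-2-methyl-8-phenylocta-3,5,7-trien-1-yl]-1,3-dioxolane | C1(OCCO1)C[C@@H](C)/C=C(CC)/C=C(CC)/C=C/c2ccccc2 | intermediate
23 | (3R,4E,6E,8E)-5,7-diethyl-3-methyl-9-phenylnona-4,6,8-trienal | O=CC[C@@H](C)/C=C(CC)/C=C(CC)/C=C/c1ccccc1 | intermediate
24 | methyl 2-(bromomethyl)prop-2-enoate | COC(=O)C(=C)CBr | starting material
25 | bromo[2-(methoxycarbonyl)prop-2-en-1-yl]zinc | COC(=O)C(=C)C[Zn]Br | intermediate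
26 | methyl (6R,7E,9E,11E)-8,10-diethyl-4-hydroxy-6-methyl-2-methylidene-12-phenyldodeca-7,9,11-trienoate (C4 epimers) | COC(=O)C(=C)CC(O)C[C@@H](C)/C=C(CC)/C=C(CC)/C=C/c1ccccc1 | intermediate
27 | methyl (6R,7E,9E,11E)-8,10-diethyl-6-methyl-2-methylidene-4-oxo-12-phenyldodeca-7,9,11-trienoate | COC(=O)C(=C)CC(=O)C[C@@H](C)/C=C(CC)/C=C(CC)/C=C/c1ccccc1 | intermediate
28 | methyl (2E,6R,7E,9E,11E)-8,10-diethyl-2,6-dimethyl-4-oxo-12-phenyldodeca-2,7,9,11-tetraenoate | COC(=O)/C(C)=C/C(=O)C[C@@H](C)/C=C(CC)/C=C(CC)/C=C/c1ccccc1 | intermediate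
29 | methyl (1R,3aS,4R,5S,7aS)-5,7-diethyl-1,4-dimethyl-3-oxo-5-[(E)-2-phenylethenyl]-2,3,3a,4,5,7a-hexahydro-1H-indene-4-carboxylate | CCC1=C[C@@](/C=C/c2ccccc2)(CC)[C@](C)(C(=O)OC)[C@H]2C(=O)C[C@@H](C)[C@H]12 | intermediate
30 | potassium (1S,3aS,4R,5S,7aS)-5,7-diethyl-4-(methoxycarbonyl)-1,4-dimethyl-5-[(E)-2-phenylethenyl]-3a,4,5,7a-tetrahydro-1H-inden-3-olate | CCC1=C[C@@](/C=C/c2ccccc2)(CC)[C@](C)(C(=O)OC)[C@H]2C([O-])=C[C@@H](C)[C@H]12.[K+] | intermediate
31 | methyl (1S,3aS,4R,5S,7aS)-5,7-diethyl-1,4-dimethyl-5-[(E)-2-phenylethenyl]-3-[(trifluoromethanesulfonyl)oxy]-3a,4,5,7a-tetrahydro-1H-indene-4-carboxylate | CCC1=C[C@@](/C=C/c2ccccc2)(CC)[C@](C)(C(=O)OC)[C@H]2C(OS(=O)(=O)C(F)(F)F)=C[C@@H](C)[C@H]12 | intermediate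
32 | methyl (1R,3aR,4R,5S,7aS)-3,5,7-triethyl-1,4-dimethyl-5-[(E)-2-phenylethenyl]-3a,4,5,7a-tetrahydro-1H-indene-4-carboxylate | CCC1=C[C@@](/C=C/c2ccccc2)(CC)[C@](C)(C(=O)OC)[C@H]2C(CC)=C[C@@H](C)[C@H]12 | intermediate
33 | sodium (1R,3aR,4R,5S,7aS)-3,5,7-triethyl-1,4-dimethyl-5-[(E)-2-phenylethenyl]-3a,4,5,7a-tetrahydro-1H-indene-4-carboxylate | CCC1=C[C@@](/C=C/c2ccccc2)(CC)[C@](C)(C(=O)[O-])[C@H]2C(CC)=C[C@@H](C)[C@H]12.[Na+] | intermediate
34 | spiculoic acid B, (1R,3aR,4R,5S,7aS)-3,5,7-triethyl-1,4-dimethyl-5-[(E)-2-phenylethenyl]-3a,4,5,7a-tetrahydro-1H-indene-4-carboxylic acid | CCC1=C[C@@](/C=C/c2ccccc2)(CC)[C@](C)(C(=O)O)[C@H]2C(CC)=C[C@@H](C)[C@H]12 | target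

**Step count and risks**

Total steps: 19. Longest linear sequence: 18 steps (1 to 34 through steps 1–4 and 6–19); step 5 makes the ylide that is used twice.

The three steps most likely to fail, with fallbacks:

- **Step 15 (oxidation and isomerisation to the E dienophile).** The base-mediated shift might stall or give some Z isomer, and 26 might lactonise before it is oxidised. The fallback sets out from 23 and comes back at 28. A Nozaki–Hiyama–Kishi addition of methyl (2E)-3-iodo-2-methylprop-2-enoate to 23 (CrCl2, NiCl2 cat., DMF, rt) carries the E geometry in from the reagent and gives methyl (2E,6R,7E,9E,11E)-8,10-diethyl-4-hydroxy-2,6-dimethyl-12-phenyldodeca-2,7,9,11-tetraenoate F1 as a C4 epimer mixture. Dess–Martin oxidation of this alcohol gives 28 directly.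

- **Step 16 (cycloaddition).** Two quaternary carbons are joined, and the tether ketone competes with the ester for the endo position, which would give the cis-fused isomer. The fallback sets out from 28 and comes back at 29; it runs the cycloaddition one oxidation level lower so that only the ester activates and directs.
  - Reduction with (S)-2-methyl-CBS-oxazaborolidine and catecholborane (toluene, −78 °C; alkenyl as the large group) gives methyl (2E,4R,6R,7E,9E,11E)-8,10-diethyl-4-hydroxy-2,6-dimethyl-12-phenyldodeca-2,7,9,11-tetraenoate F2.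
  - TBSCl and imidazole give methyl (2E,4R,6R,7E,9E,11E)-4-{[tert-butyl(dimethyl)silyl]oxy}-8,10-diethyl-2,6-dimethyl-12-phenyldodeca-2,7,9,11-tetraenoate F3. Its 4R silyloxy group is matched with the C6 methyl group, since both allylic hydrogens eclipse their alkenes.
  - Heating (toluene, BHT, 150 °C) gives methyl (1R,3R,3aS,4R,5S,7aS)-3-{[tert-butyl(dimethyl)silyl]oxy}-5,7-diethyl-1,4-dimethyl-5-[(E)-2-phenylethenyl]-2,3,3a,4,5,7a-hexahydro-1H-indene-4-carboxylate F4.
  - Bu4NF buffered with AcOH gives methyl (1R,3R,3aS,4R,5S,7aS)-5,7-diethyl-3-hydroxy-1,4-dimethyl-5-[(E)-2-phenylethenyl]-2,3,3a,4,5,7a-hexahydro-1H-indene-4-carboxylate F5, and Dess–Martin oxidation returns 29.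

- **Step 18 (ethylation of the hindered alkenyl triflate).** Beta-hydride elimination would give the reduced alkene. The fallback sets out from 31 and comes back at 32. A Stille coupling with tributyl(vinyl)stannane (Pd(PPh3)4, LiCl, THF, 65 °C), which has no beta-hydrogen problem, gives methyl (1R,3aR,4R,5S,7aS)-3-ethenyl-5,7-diethyl-1,4-dimethyl-5-[(E)-2-phenylethenyl]-3a,4,5,7a-tetrahydro-1H-indene-4-carboxylate F6. Diimide generated from 2-nitrobenzenesulfonylhydrazide and Et3N (CH2Cl2, rt) then saturates only the monosubstituted vinyl group and gives 32.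

**Further compounds**
F1 | step 15 | methyl (2E,6R,7E,9E,11E)-8,10-diethyl-4-hydroxy-2,6-dimethyl-12-phenyldodeca-2,7,9,11-tetraenoate (C4 epimers) | COC(=O)/C(C)=C/C(O)C[C@@H](C)/C=C(CC)/C=C(CC)/C=C/c1ccccc1
F2 | step 16 | methyl (2E,4R,6R,7E,9E,11E)-8,10-diethyl-4-hydroxy-2,6-dimethyl-12-phenyldodeca-2,7,9,11-tetraenoate | COC(=O)/C(C)=C/[C@H](O)C[C@@H](C)/C=C(CC)/C=C(CC)/C=C/c1ccccc1
F3 | step 16 | methyl (2E,4R,6R,7E,9E,11E)-4-{[tert-butyl(dimethyl)silyl]oxy}-8,10-diethyl-2,6-dimethyl-12-phenyldodeca-2,7,9,11-tetraenoate | COC(=O)/C(C)=C/[C@H](O[Si](C)(C)C(C)(C)C)C[C@@H](C)/C=C(CC)/C=C(CC)/C=C/c1ccccc1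
F4 | step 16 | methyl (1R,3R,3aS,4R,5S,7aS)-3-{[tert-butyl(dimethyl)silyl]oxy}-5,7-diethyl-1,4-dimethyl-5-[(E)-2-phenylethenyl]-2,3,3a,4,5,7a-hexahydro-1H-indene-4-carboxylate | CCC1=C[C@@](/C=C/c2ccccc2)(CC)[C@](C)(C(=O)OC)[C@H]2[C@H](O[Si](C)(C)C(C)(C)C)C[C@@H](C)[C@H]12
F5 | step 16 | methyl (1R,3R,3aS,4R,5S,7aS)-5,7-diethyl-3-hydroxy-1,4-dimethyl-5-[(E)-2-phenylethenyl]-2,3,3a,4,5,7a-hexahydro-1H-indene-4-carboxylate | CCC1=C[C@@](/C=C/c2ccccc2)(CC)[C@](C)(C(=O)OC)[C@H]2[C@H](O)C[C@@H](C)[C@H]12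
F6 | step 18 | methyl (1R,3aR,4R,5S,7aS)-3-ethenyl-5,7-diethyl-1,4-dimethyl-5-[(E)-2-phenylethenyl]-3a,4,5,7a-tetrahydro-1H-indene-4-carboxylate | CCC1=C[C@@](/C=C/c2ccccc2)(CC)[C@](C)(C(=O)OC)[C@H]2C(C=C)=C[C@@H](C)[C@H]12
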